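**Retrosynthetic overview**

- Target ⇐ fluoride removal of three silyl ethers from the silyl-protected flavanone.
- Rings C and A are closed in one pot from two acyclic fragments. Ring C forms first (O1–C8a, alkoxide addition–elimination on an α-oxo ketene dithioacetal). Ring A follows (C8–C8a Michael addition–elimination, C4a–C5 Claisen closure, aromatisation).
- Fragment 1 (aryl, C2, C3, C4, C4a, C8a): C2 is set as an (S)-carbinol by a catalytic enantioselective Mukaiyama aldol, and its C–O bond is never broken afterwards.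
- Fragment 2 (C5–C8, 7-OMe, side chain): a β-methoxy enoate whose (Z)-alkene comes from a Z-selective Wittig reaction of silyloxyacetone.
- Ring B is bought as 3,4-dihydroxybenzaldehyde.

Assumption: compounds 3, 6, 7 and 9 are taken as catalogue items, and the (S,S)-bisphosphoramide is assumed to direct Si-face attack (the sense is checked by Mosher analysis on 5 and the catalyst enantiomer swapped if it is reversed).

**Route**

Step 1
Reactants: 1 3,4-dihydroxybenzaldehyde
Product: 2 3,4-bis(tert-butyldimethylsilyloxy)benzaldehyde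
Conditions: TBSCl (2.3 equiv), imidazole (5 equiv), DMF, 0 °C → rt
Reagents that add atoms: tert-butyldimethylsilyl chloride, CC(C)(C)[Si](C)(C)Cl
Why: Imidazole-promoted O-silylation masks the catechol for the later carbanion steps and is removable with fluoride without base.

Step 2
Reactants: 3 4,4-bis(methylsulfanyl)but-3-en-2-one
Product: 4 [4,4-bis(methylsulfanyl)buta-1,3-dien-2-yl]oxy(trimethyl)silane
Conditions: LiN(iPr)2 (1.1 equiv), THF, −78 °C; Me3SiCl; non-aqueous work-up
Reagents that add atoms: chlorotrimethylsilane, C[Si](C)(C)Cl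
Why: Kinetic deprotonation of the only α-methyl group and O-silylation (silyl enol ether formation) gives the 2-siloxydiene needed for a Mukaiyama aldol.

Step 3
Reactants: 2 3,4-bis(tert-butyldimethylsilyloxy)benzaldehyde; 4 [4,4-bis(methylsulfanyl)buta-1,3-dien-2-yl]oxy(trimethyl)silane
Product: 5 (S)-1-[3,4-bis(tert-butyldimethylsilyloxy)phenyl]-1-hydroxy-5,5-bis(methylsulfanyl)pent-4-en-3-one
Conditions: SiCl4 (1.1 equiv), (S,S)-bisphosphoramide N,N'-bis[(11bS)-3,5-dimethyl-4-oxido-3,5-dihydro-4H-dinaphtho[2,1-d:1',2'-f][1,3,2]diazaphosphepin-4-yl]-N,N'-dimethylpentane-1,5-diamine (5 mol %), iPr2NEt (10 mol %), CH2Cl2, −78 °C; cold sat. aq. NaHCO3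
Reagents that add atoms: none
Why: Lewis-base-catalysed, SiCl4-mediated Mukaiyama aldol (Denmark type), in which the chiral phosphoramide-bound silyl cation activates the aldehyde and the enol ether CH2 adds to its Si face, setting the (S)-carbinol that becomes C2; the acid-free work-up keeps the adduct acyclic.

Step 4
Reactants: 6 (3-carboxypropyl)triphenylphosphonium bromide; 7 1-(tert-butyldimethylsilyloxy)propan-2-one
Product: 8 (Z)-6-(tert-butyldimethylsilyloxy)-5-methylhex-4-enoic acid
Conditions: KN(SiMe3)2 (2.05 equiv), THF, 0 °C; then 7, −78 °C → rt; aq. HCl to pH 4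
Reagents that add atoms: none
Why: Wittig olefination in Still's Z-selective variant, where a non-stabilised ylide and an α-silyloxy ketone give the trisubstituted alkene with the chain cis to CH2OSi, which is the (Z)-geometry of the side chain.

Step 5
Reactants: 8 (Z)-6-(tert-butyldimethylsilyloxy)-5-methylhex-4-enoic acid; 9 potassium methyl malonate
Product: 11 methyl (Z)-8-(tert-butyldimethylsilyloxy)-7-methyl-3-oxooct-6-enoate, via acyl imidazolide 10 (not isolated)
Conditions: 1,1'-carbonyldiimidazole (1.2 equiv), THF, rt; then 9 (2 equiv), MgCl2, Et3N, MeCN, rt → 45 °C; aq. citric acid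
Reagents that add atoms: none
Why: Masamune–Brooks homologation, in which the acyl imidazolide C-acylates the magnesium enolate of the malonate half-ester and decarboxylation on work-up gives the β-keto ester without touching the alkene.

Step 6
Reactants: 11 methyl (Z)-8-(tert-butyldimethylsilyloxy)-7-methyl-3-oxooct-6-enoate
Product: 12 methyl (2E,6Z)-8-(tert-butyldimethylsilyloxy)-3-methoxy-7-methylocta-2,6-dienoate
Conditions: NaH (1.1 equiv), Me2SO4 (1.2 equiv), THF–DMPU, 0 °C → rt
Reagents that add atoms: dimethyl sulfate, COS(=O)(=O)OC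
Why: O-alkylation of the sodium enolate by a hard electrophile in a dipolar aprotic medium gives the β-methoxy enoate, which installs the future 7-OMe and removes the 1,3-dicarbonyl acidity; either enol-ether isomer is usable because the geometry is lost in the dienolate.

Step 7
Reactants: 5 (S)-1-[3,4-bis(tert-butyldimethylsilyloxy)phenyl]-1-hydroxy-5,5-bis(methylsulfanyl)pent-4-en-3-one; 12 methyl (2E,6Z)-8-(tert-butyldimethylsilyloxy)-3-methoxy-7-methylocta-2,6-dienoate
Product: 15 (2S)-2-[3,4-bis(tert-butyldimethylsilyloxy)phenyl]-8-[(2Z)-4-(tert-butyldimethylsilyloxy)-3-methylbut-2-en-1-yl]-5-hydroxy-7-methoxy-2,3-dihydro-4H-chromen-4-one, via methylsulfanyl pyranone 13 (not isolated), via pyranonyl dienoate 14 (not isolated)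
Conditions: 5, LiN(SiMe3)2 (1.05 equiv), THF, −78 → 0 °C; then added to the lithium dienolate of 12 [12 (1.3 equiv), LiN(iPr)2 (1.3 equiv), THF–DMPU, −78 °C], −78 → −20 °C; then LiN(SiMe3)2 (1.5 equiv), → 0 °C; AcOH quench at −40 °C
Reagents that add atoms: none
Why: Proposed new method: the lithium alkoxide of 5 displaces one MeS group of the α-oxo ketene dithioacetal by 6-endo addition–elimination (ring C; the C2–O bond is untouched, so the S configuration is carried over), the γ-carbon of the dienolate of 12 then displaces the second MeS group at the same carbon, and the resulting doubly vinylogous C–H acid is deprotonated and closes from the pyranone α-carbon onto its own ester with loss of methoxide and tautomerisation to the phenol (ring A), a Michael–Dieckmann benzannulation whose closest known relatives are the Staunton–Weinreb annulation of methoxypyranones and the Junjappa–Ila aromatic annulation of α-oxo ketene dithioacetals.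

Step 8
Reactants: 15 (2S)-2-[3,4-bis(tert-butyldimethylsilyloxy)phenyl]-8-[(2Z)-4-(tert-butyldimethylsilyloxy)-3-methylbut-2-en-1-yl]-5-hydroxy-7-methoxy-2,3-dihydro-4H-chromen-4-one
Product: 16 (2S)-2-(3,4-dihydroxyphenyl)-5-hydroxy-8-[(2Z)-4-hydroxy-3-methylbut-2-en-1-yl]-7-methoxy-2,3-dihydro-4H-chromen-4-one
Conditions: HF·pyridine (excess), THF–pyridine, 0 °C → rt; pH 7 buffer work-up
Reagents that add atoms: none
Why: Fluoride-mediated desilylation of the two aryl and one allylic silyl ethers under mildly acidic conditions, which avoids the base-induced ring opening that racemises 5-hydroxyflavanones and leaves the (Z)-allylic alcohol intact.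

**Compound list**

1 | 3,4-dihydroxybenzaldehyde | O=Cc1ccc(O)c(O)c1 | starting material
2 | 3,4-bis(tert-butyldimethylsilyloxy)benzaldehyde | O=Cc1ccc(O[Si](C)(C)C(C)(C)C)c(O[Si](C)(C)C(C)(C)C)c1 | intermediate
3 | 4,4-bis(methylsulfanyl)but-3-en-2-one | CC(=O)C=C(SC)SC | starting material
4 | [4,4-bis(methylsulfanyl)buta-1,3-dien-2-yl]oxy(trimethyl)silane | C=C(O[Si](C)(C)C)C=C(SC)SC | intermediate
5 | (S)-1-[3,4-bis(tert-butyldimethylsilyloxy)phenyl]-1-hydroxy-5,5-bis(methylsulfanyl)pent-4-en-3-one | CSC(SC)=CC(=O)C[C@H](O)c1ccc(O[Si](C)(C)C(C)(C)C)c(O[Si](C)(C)C(C)(C)C)c1 | intermediate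
6 | (3-carboxypropyl)triphenylphosphonium bromide | OC(=O)CCC[P+](c1ccccc1)(c1ccccc1)c1ccccc1.[Br-] | starting material
7 | 1-(tert-butyldimethylsilyloxy)propan-2-one | CC(=O)CO[Si](C)(C)C(C)(C)C | starting material
8 | (Z)-6-(tert-butyldimethylsilyloxy)-5-methylhex-4-enoic acid | OC(=O)CC/C=C(/C)CO[Si](C)(C)C(C)(C)C | intermediate
9 | potassium methyl malonate | COC(=O)CC(=O)[O-].[K+] | starting material
10 | (Z)-6-(tert-butyldimethylsilyloxy)-1-(imidazol-1-yl)-5-methylhex-4-en-1-one (acyl imidazolide, not isolated) | O=C(CC/C=C(/C)CO[Si](C)(C)C(C)(C)C)n1ccnc1 | intermediate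
11 | methyl (Z)-8-(tert-butyldimethylsilyloxy)-7-methyl-3-oxooct-6-enoate | COC(=O)CC(=O)CC/C=C(/C)CO[Si](C)(C)C(C)(C)C | intermediate
12 | methyl (2E,6Z)-8-(tert-butyldimethylsilyloxy)-3-methoxy-7-methylocta-2,6-dienoate | COC(=O)/C=C(/OC)CC/C=C(/C)CO[Si](C)(C)C(C)(C)C | intermediate
13 | (S)-2-[3,4-bis(tert-butyldimethylsilyloxy)phenyl]-6-(methylsulfanyl)-2,3-dihydro-4H-pyran-4-one (not isolated) | CSC1=CC(=O)C[C@@H](c2ccc(O[Si](C)(C)C(C)(C)C)c(O[Si](C)(C)C(C)(C)C)c2)O1 | intermediate
14 | methyl (2E,6Z)-4-{(2S)-2-[3,4-bis(tert-butyldimethylsilyloxy)phenyl]-4-oxo-3,4-dihydro-2H-pyran-6-yl}-8-(tert-butyldimethylsilyloxy)-3-methoxy-7-methylocta-2,6-dienoate (both C4 epimers, not isolated) | COC(=O)/C=C(/OC)C(C/C=C(/C)CO[Si](C)(C)C(C)(C)C)C1=CC(=O)C[C@@H](c2ccc(O[Si](C)(C)C(C)(C)C)c(O[Si](C)(C)C(C)(C)C)c2)O1 | intermediate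
15 | (2S)-2-[3,4-bis(tert-butyldimethylsilyloxy)phenyl]-8-[(2Z)-4-(tert-butyldimethylsilyloxy)-3-methylbut-2-en-1-yl]-5-hydroxy-7-methoxy-2,3-dihydro-4H-chromen-4-one | COc1cc(O)c2c(c1C/C=C(/C)CO[Si](C)(C)C(C)(C)C)O[C@H](c1ccc(O[Si](C)(C)C(C)(C)C)c(O[Si](C)(C)C(C)(C)C)c1)CC2=O | intermediate
16 | (2S)-2-(3,4-dihydroxyphenyl)-5-hydroxy-8-[(2Z)-4-hydroxy-3-methylbut-2-en-1-yl]-7-methoxy-2,3-dihydro-4H-chromen-4-one | COc1cc(O)c2c(c1C/C=C(/C)CO)O[C@H](c1ccc(O)c(O)c1)CC2=O | target

**Totals**

Total step count: 8. Longest linear sequence: 5 steps (steps 4, 5, 6, 7, 8).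

**Three steps most likely to fail**

Step 7 (one-pot closure of rings C and A). The risks are proton transfer from C3 of 13 to the dienolate instead of conjugate addition, α- instead of γ-attack of the dienolate, and loss of ee by retro-aldol of the alkoxide of 5 or by base-induced opening of ring C. The fallback separates the two ring closures and makes the C–C bond under Lewis-acid instead of anionic conditions; it sets out from 5 (and 12) and comes back at 15. 5 is closed with CF3CO2H (5 mol %) in CH2Cl2 at 0 °C to 13, which is now isolated. 3-Chloroperbenzoic acid (1.0 equiv, CH2Cl2, −40 °C) then oxidises the sulfide to the more electrophilic sulfoxide (2S)-2-[3,4-bis(tert-butyldimethylsilyloxy)phenyl]-6-(methylsulfinyl)-2,3-dihydro-4H-pyran-4-one F1. In parallel 12 is converted with LiN(iPr)2 and Me3SiCl (THF, −78 °C) into the vinylogous silyl ketene acetal (6Z)-8-(tert-butyldimethylsilyloxy)-1,3-dimethoxy-7-methyl-1-(trimethylsilyloxy)octa-1,3,6-triene F2. Mukaiyama–Michael addition–elimination of F2 to F1 (Me3SiOTf 10 mol %, CH2Cl2, −78 °C) gives 14, which is isolated. KOtBu (2.2 equiv, THF, −78 → −20 °C) then effects the vinylogous Dieckmann closure and aromatisation to 15.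

Step 3 (enantioselective Mukaiyama aldol). The risks are insufficient ee with this untested push–pull diene, the wrong facial sense, or premature cyclisation to 13. The fallback replaces asymmetric catalysis by resolution; it sets out from 2 and 3 (4 is skipped) and comes back at 5. LiN(iPr)2 (THF, −78 °C) converts 3 into its lithium enolate, which adds to 2 to give the racemic aldol rac-1-[3,4-bis(tert-butyldimethylsilyloxy)phenyl]-1-hydroxy-5,5-bis(methylsulfanyl)pent-4-en-3-one F3. Acylative kinetic resolution follows with (R)-benzotetramisole [(R)-2-phenyl-2,3-dihydroimidazo[2,1-b][1,3]benzothiazole, 5 mol %; the enantiomer that acylates the (R)-carbinol], isobutyric anhydride (0.6 equiv) and iPr2NEt in CHCl3 at 0 °C. It converts the unwanted enantiomer into (R)-1-[3,4-bis(tert-butyldimethylsilyloxy)phenyl]-5,5-bis(methylsulfanyl)-3-oxopent-4-en-1-yl 2-methylpropanoate F4 and leaves (S)-5 (at most 50 %), which is separated by chromatography.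

Step 4 (Z-selective Wittig). The risks are enolisation of ketone 7 by the basic ylide and a Z:E ratio too low to purify. The fallback fixes the geometry by a stereospecific elimination from a purified diastereomer instead of by kinetic selectivity (Horner–Wittig, Warren variant); it sets out from 6 (and 7) and comes back at 8. 6 is hydrolysed with aqueous NaOH at reflux, with loss of benzene, to 4-(diphenylphosphoryl)butanoic acid F5. Its dianion (n-BuLi 2.1 equiv, THF, −78 °C) adds to 7 to give two separable β-hydroxy phosphine oxides, (4S*,5R*)-6-(tert-butyldimethylsilyloxy)-4-(diphenylphosphoryl)-5-hydroxy-5-methylhexanoic acid F6 and (4S*,5S*)-6-(tert-butyldimethylsilyloxy)-4-(diphenylphosphoryl)-5-hydroxy-5-methylhexanoic acid F7. NaH (DMF, 50 °C) on pure F6 gives 8 by syn-elimination of diphenylphosphinate; F7 would give the (E)-acid and is discarded.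

Further compounds
F1 | step 7 | (2S)-2-[3,4-bis(tert-butyldimethylsilyloxy)phenyl]-6-(methylsulfinyl)-2,3-dihydro-4H-pyran-4-one (sulfoxide epimers) | CS(=O)C1=CC(=O)C[C@@H](c2ccc(O[Si](C)(C)C(C)(C)C)c(O[Si](C)(C)C(C)(C)C)c2)O1
F2 | step 7 | (6Z)-8-(tert-butyldimethylsilyloxy)-1,3-dimethoxy-7-methyl-1-(trimethylsilyloxy)octa-1,3,6-triene (diene geometry unassigned) | COC(O[Si](C)(C)C)=CC(OC)=CC/C=C(/C)CO[Si](C)(C)C(C)(C)C
F3 | step 3 | rac-1-[3,4-bis(tert-butyldimethylsilyloxy)phenyl]-1-hydroxy-5,5-bis(methylsulfanyl)pent-4-en-3-one | CSC(SC)=CC(=O)CC(O)c1ccc(O[Si](C)(C)C(C)(C)C)c(O[Si](C)(C)C(C)(C)C)c1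
F4 | step 3 | (R)-1-[3,4-bis(tert-butyldimethylsilyloxy)phenyl]-5,5-bis(methylsulfanyl)-3-oxopent-4-en-1-yl 2-methylpropanoate | CSC(SC)=CC(=O)C[C@@H](OC(=O)C(C)C)c1ccc(O[Si](C)(C)C(C)(C)C)c(O[Si](C)(C)C(C)(C)C)c1
F5 | step 4 | 4-(diphenylphosphoryl)butanoic acid | OC(=O)CCCP(=O)(c1ccccc1)c1ccccc1
F6 | step 4 | (4S*,5R*)-6-(tert-butyldimethylsilyloxy)-4-(diphenylphosphoryl)-5-hydroxy-5-methylhexanoic acid (racemic, one enantiomer drawn) | OC(=O)CC[C@H](P(=O)(c1ccccc1)c1ccccc1)[C@](C)(O)CO[Si](C)(C)C(C)(C)C
F7 | step 4 | (4S*,5S*)-6-(tert-butyldimethylsilyloxy)-4-(diphenylphosphoryl)-5-hydroxy-5-methylhexanoic acid (racemic, one enantiomer drawn) | OC(=O)CC[C@H](P(=O)(c1ccccc1)c1ccccc1)[C@@](C)(O)CO[Si](C)(C)C(C)(C)C
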